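Target is made in solution, over-reaction takes it from there, and crystals take up whatever exceeds the solubility.

    gas phase ⇌ dissolved gas, rate k1*(csat - [dissolved gas]) (k1 = 1.20 × 10⁻⁴ s⁻¹, csat = 11 mM)
    starting material + dissolved gas → target (k2 = 0.00204 M⁻¹ s⁻¹)
    target → over-reaction product (k3 = 5.10 × 10⁻⁵ s⁻¹)
    crystals ⇌ target, rate k4*(cs4 - [target]) while solid is left; crystals form when [target] > cs4 (cs4 = 0.68 mM, k4 = 9.51 × 10⁻⁴ s⁻¹)
starting material 20 mM; gas phase 11 mM (held); time 20 h
* target and crystals together at 20 h, in percent of the starting material charged
* concentration of dissolved gas in solution at 20 h, in percent of saturation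
- for target the crystals are counted in
- as a solid, counted per litre of solution: crystals
- at the start none of the gas is dissolved
- run time (flask): 20 h

Two rates compete in this flask. The first is the making of target. The transfer could deliver 475% of the charge by 20 h, so gas enters as a level and not as a third rate. Setting transfer equal to consumption at the full charge gives that level, and from it the rate of making:

[dissolved gas] = 11 mM × 1.20 × 10⁻⁴ s⁻¹ / (1.20 × 10⁻⁴ s⁻¹ + 0.00204 M⁻¹ s⁻¹ × 20 mM) = 8.21 mM

making = 0.00204 M⁻¹ s⁻¹ × 20 mM × 8.21 mM = 1.21 mM h⁻¹

The second rate is the loss. Crystals exchange with solution in about 0.292 h, faster than over-reaction's 5.45 h, so while crystals stand, dissolved target stays near 0.68 mM: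

leak = 5.10 × 10⁻⁵ s⁻¹ × 0.68 mM = 0.125 mM h⁻¹

This leak, the rate of over-reaction with dissolved target held at its solubility, contains no charge of starting material. Making is 9.68 times the leak. With gas held at its level, the limiting reagent decays pseudo-first-order:

starting material left = 29.9%

lost to the leak = 0.125 mM h⁻¹ × 20 h / 20 mM = 12.5%

This reckoning gives y = 57.6%, and for the gas, with that starting material left, sat = 90.8%.

The forecast gives 54.8% (52.5% to 57%) and 89.6% (88% to 91.5%), both lower than reckoned here, and it holds, as the leak above does, that “only that dissolved portion over-reacts”.

The simulation gives y = 55.6% and sat = 89.4%, with over-reaction product at 14.6% against the reckoned 12.5%. A neighbouring flask charged with 8.0 mM of starting material, run for the same 20 h, takes the same leak as a larger share of a smaller charge: 31.2%. That flask still holds crystals at 34.9%, gives y = 43.6%, and shows over-reaction product at 30.1%.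

The constants were set for the occasion; the rest is arithmetic.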